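Readings and results are simulated on assumed constants, and the scatter is random.

Read the fall, not the rise.

| setting | alder | larch | flask |
|---|---|---|---|
| Sub | 20 mM | 20 mM | 20 mM |
| Ptn | 1.5 equiv | 2.3 equiv | 1.05 equiv |
| remark | run made earlier | run made earlier |  |
| time |  |  | 5.0 h |
| volume of the second phase over the first |  |  | 0.25 |

| run | time / h | Sub.Ptn2 / % |
|---|---|---|
| alder | 0.250 | 6.6 |
| alder | 0.500 | 16.9 |
| alder | 1.33 | 31.4 |
| alder | 3.00 | 21.2 |
| larch | 0.250 | 9.4 |
| larch | 0.500 | 21.7 |
| larch | 1.33 | 36.3 |
| larch | 3.00 | 15.8 |

(readings scatter by 1 percentage point)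

- in the second phase: Ptn; everything else is in the first
- charges count per volume of the first phase; a concentration in a rate is the amount of a species over the volume of its own phase; every rate counts per litre of the first phase
- the earlier runs hold the two phases in the same ratio of volumes as the flask asked about

- Monday's: doubling the amount of Ptn, all else as stated
- Sunday's: doubling the transfer coefficient of Ptn, all else as stated

* amount of Sub.Ptn2 at 5.0 h, in percent of the Sub charged
* the change that raises the amount of Sub.Ptn2 at 5.0 h, in percent of the Sub charged most ("none" if none brings more than 2 percentage points) (Monday's / Sunday's / none)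
* amount of Sub.Ptn2 at 5.0 h, in percent of the Sub charged, after Monday's

What do the two runs show about Sub.Ptn2? Its share of the Sub charged climbs to a highest reading at 1.33 h in both alder and larch and then drops, so I expect the flask to stand on the falling side at 5.0 h.

How do you put a number on that fall? I treat it as pseudo-first-order and take the halving time, the time in which the reading falls by a factor of 2 after its highest reading, which gives 2.95 h for alder and 1.39 h for larch, so the run with more Ptn falls faster, as far as two readings each can tell.

But the flask is neither run, so what then? With 1.05 equiv it has less Ptn than alder, and two runs do not place its halving time for me, so as a rough estimate I take alder's 21.2 % at 3.00 h as a stand-in for the flask and run both halving times on to 5.0 h, which gives 7.83 % to 13.2 %, and I commit to the middle, 10.5 %.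

And the changes? Monday's brings the flask close to larch, whose 15.8 % at 3.00 h reckoned on with its own halving time gives 5.83 %, less than my flask, and I expect Sunday's to move the flask further down the same falling side, so I choose neither.

The forecast puts the flask at 14 % and Monday's at 7 %, with none as the best change, in the words “Neither change helps”.

The flask gives 10.4 %, and 4.81 % after Monday's; Monday's changes the answer by −5.6 percentage points and Sunday's by −1.3 points, so the choice is none.

    Ptn2 → Ofp (k = 0.0101 h⁻¹)
    Sub.Ptn2 → Ofp3 (k = 0.574 h⁻¹)
    Ptn2 ⇌ Ptn, rate k3*([Ptn2] - [Ptn]/K3) per volume of the first phase (partition coefficient = 1.33, kL = 0.431 h⁻¹)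
    Sub.Ptn2 ⇌ Ofp4 (K = 0.940, k = 0.0623 h⁻¹)
    Sub + Ptn2 → Sub.Ptn2 (k = 71.7 L mol⁻¹ h⁻¹)
    Ptn2 + Sub.Ptn2 → Ofp2 (k = 24.8 L mol⁻¹ h⁻¹)

Between 2.50 h and 5.0 h the flask's Sub.Ptn2 goes from 23.8 % to 10.4 %, a halving time of 2.11 h, longer than larch's and shorter than alder's. At 5.00 h the step to Ofp3 takes 11 times as much of the flask's Sub.Ptn2 as the step to Ofp2. For the same flask read at 12 h, the two halving times carried on from 10.4 % give 0.319 % to 2.01 %; that flask holds 1.71 %.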